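I start from the end.

| setting | Friday's | Tuesday's | Thursday's | north | west |
|---|---|---|---|---|---|
| substrate | 0.10 M | 0.10 M | 0.19 M | 0.10 M | 0.30 M |
| reagent | 0.060 M | 0.060 M | 0.060 M | 0.0600 M | 0.0600 M |
| free catalyst | 6.8 mM | 35 mM | 5.8 mM | 5.8 mM | 25 mM |
| temperature | 20 °C | 31 °C | 20 °C | 25 °C | 25 °C |
| remark | run made earlier | run made earlier | run made earlier |  |  |
| time |  |  |  | 3.0 h | 3.0 h |

- Friday's (time / min: target / %, substrate / %): 25.0: 6, 91; 50.0: 11, 84; 60.0: 14, 81; 90.0: 23, 73
- Tuesday's (time / min: target / %, substrate / %): 8.00: 29, 61; 15.0: 44, 47; 40.0: 60, 41; 90.0: 61, 42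
- Thursday's (time / min: target / %, substrate / %): 25.0: 4, 94; 50.0: 5, 91; 60.0: 9, 89; 90.0: 12, 85

(readings scatter by 1.5 percentage points)

1. the winner by amount of target, in percent of the substrate charged; "neither" if no more than 2 percentage points parts them (north / west / neither)
2. how much target is there at the end, in percent of the substrate charged: north
3. how much target is there at the end, in percent of the substrate charged: west

- a reading or a percentage of target counts all its forms, free or not

Tuesday's run reads target 60 % at 40.0 min and 61 % at 90.0 min, which matches its reagent charge over its substrate charge, 60.0 %. So I read one reagent per target, with reagent as the limiting reagent. I call the ceiling c the reagent charge over the substrate charge, held at the whole charge once that ratio passes one; in north it is 60.0 %.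

Now the settings. By hand, more substrate at equal reagent lowers c once substrate stands above reagent, and west's 0.30 M gives 20.0 %. In the readings, Thursday's 0.19 M made 22.8 mM of target by 90.0 min and Friday's 0.10 M made 23.0 mM, with 5.8 mM and 6.8 mM of catalyst. By hand, more reagent lifts c up to the whole charge, but Friday's, Tuesday's and Thursday's runs stand at 0.060 M. Catalyst and temperature leave c alone by hand and should set the pace: Tuesday, at 35 mM and 31 °C, has its plateau by 40.0 min, while Friday has 38.3 % of the same c at 90.0 min. Those two settings differ together between Tuesday's and Friday's runs, so this pair does not part them.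

Then time. North runs 2.00 of Friday's stretches. If each stretch closes the same share of the distance to c, and I let the pace go with catalyst, north's 5.8 mM against Friday's 6.8 mM gives 33.7 %. That figure counts nothing for north's warmer bath, so I commit to a rough range from it up to c. West, with 25 mM, I expect on its c. North's lower figure stands above west's ceiling, so I call north the winner without fitting a rate.

The forecast says north, with 49 % for north and 20 % for west: “That caps north at 60% and west at 20%.”

North gives 52.0 % and west 20.0 %, so north wins. North has reached 86.7 % of c, and left for 30.0 h it stands at 60.0 %. Its figure moves 5 points at 0.0527 M of reagent, where c is still 52.7 %, above west's 20.0 %.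

    substrate + catalyst intermediate A → catalyst intermediate B (k = 30.0 M⁻¹ min⁻¹, Ea = 42.0 kJ mol⁻¹)
    free catalyst + target ⇌ idle complex, settled at all times (K = 7.40 M⁻¹, ΔH = −90.0 kJ mol⁻¹)
    reagent + free catalyst ⇌ catalyst intermediate A (K = 12.0 M⁻¹, k = 5.80 M⁻¹ min⁻¹, Ea = 66.0 kJ mol⁻¹, ΔH = −24.0 kJ mol⁻¹)
    catalyst intermediate B → free catalyst + target (k = 0.120 min⁻¹, Ea = 97.0 kJ mol⁻¹)
    (constants at 25 °C)

The neighbour is north with 0.15 M of reagent. The ratio is 1.50, so c is 100 % and substrate takes over as the limiting charge. That flask gives 83.3 % at 3.00 h, with 14 % of its substrate and 42 % of its reagent still there, unbound.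

Readings and results were computed with constants of no real substance.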